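**Strategy.** Ring B (C4a–C5–C6–C7–C8–C8a, octahydronaphthalene numbering) is closed last and is the only ring made in the route: ring A derives from benzoic acid (Birch methylation, then oxidation to a prochiral 4,4-disubstituted cyclohexadienone) and the pyrrolinone is bought. A catalytic enantioselective Diels–Alder reaction of a 2-silyloxy diene with the C4a=C8a double bond forms C4a–C5 and C8–C8a at once. It exploits the cis C4a/C8a fusion, the quaternary C1 flanked by two enone β-carbons, and the 6,8-dimethyl pattern; the temporary C7 oxygen steers regiochemistry, lets both methyl centres equilibrate and is then excised. Claisen transfer from C4–O to C2, side-chain ketone coupling and tetramate addition complete the synthesis.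

Key step: step 6

Remark on numbering: the target's carbocycle is numbered C1 (quaternary), C2, C3=C4, C4a, C5–C8, C8a; ring A = C1/C2/C3/C4/C4a/C8a, ring B = C4a/C5/C6/C7/C8/C8a; the side chain on C2 is C1′–C10′. The target is a cis-fused decalin (4a-H and 8a-H on the same face), the 8-methyl is anti to C1, and the C1 methyl, C1′, C5 and C8 lie on one face of ring A.

Assumption: the (R)-configured oxazaborolidinium ion is taken to activate the enone double bond that leads to 9 as drawn; should it prefer the other one, its enantiomer is used.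

Step 1
Reactants: 1 benzoic acid
Product: 3 1-methylcyclohexa-2,5-diene-1-carboxylic acid, via dilithium enediolate 2 (not isolated)
Conditions: Li, NH3 (l), THF, −78 °C; MeI, −78 °C → rt; HCl work-up
Reagents that add atoms: iodomethane CI
Why: Birch reductive alkylation, in which dissolving-metal reduction gives the cross-conjugated enediolate that is methylated at the ipso carbon, so the future quaternary C1 is installed on a carbocycle that never has to be closed.

Step 2
Reactants: 3 1-methylcyclohexa-2,5-diene-1-carboxylic acid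
Product: 4 (1-methylcyclohexa-2,5-dien-1-yl)methanol
Conditions: LiAlH4, Et2O, 0 °C → rt
Reagents that add atoms: none
Why: Hydride reduction of the carboxylic acid to the primary alcohol should leave the skipped, unconjugated diene untouched.

Step 3
Reactants: 4 (1-methylcyclohexa-2,5-dien-1-yl)methanol
Product: 5 4-methoxybenzyl ether of 4
Conditions: NaH, 4-methoxybenzyl chloride, Bu4NI (cat.), THF/DMF, 0 °C → rt
Reagents that add atoms: 4-methoxybenzyl chloride COc1ccc(CCl)cc1
Why: Williamson etherification gives a base-stable ether that can later be removed oxidatively in the presence of silyl ethers and that makes this arm larger than the methyl group.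

Step 4
Reactants: 5 4-methoxybenzyl ether of 4
Product: 6 4-[(4-methoxybenzyloxy)methyl]-4-methylcyclohexa-2,5-dien-1-one
Conditions: dirhodium tetracaprolactamate Rh2(cap)4 (1 mol %), t-BuOOH (70 % aq.), K2CO3, CH2Cl2, rt
Reagents that add atoms: tert-butyl hydroperoxide CC(C)(C)OO
Why: Catalytic allylic C–H oxidation should occur at the doubly allylic CH2, the weakest C–H bond of the molecule, to give the mirror-symmetric cyclohexa-2,5-dienone.

Step 5
Reactants: 7 2-methylpent-1-en-3-one
Product: 8 (3Z)-2-methyl-3-(triisopropylsilyloxy)penta-1,3-diene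
Conditions: i-Pr3SiOTf, Et3N, CH2Cl2, 0 °C
Reagents that add atoms: triisopropylsilyl trifluoromethanesulfonate CC(C)[Si](OS(=O)(=O)C(F)(F)F)(C(C)C)C(C)C
Why: Soft enolisation and O-silylation of the ethyl ketone should give the (Z)-silyl dienol ether, in which the oxygen makes the methyl-bearing terminus the nucleophilic end of the diene.

Step 6
Reactants: 6 4-[(4-methoxybenzyloxy)methyl]-4-methylcyclohexa-2,5-dien-1-one, 8 (3Z)-2-methyl-3-(triisopropylsilyloxy)penta-1,3-diene
Product: 9 cis-fused adduct (ring A C4 enone; ring B 7-silyl enol ether; 4a-H/8a-H/8-H on the face of the CH2OPMB arm)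
Conditions: (R)-o-tolyl-CBS oxazaborolidine (20 mol %), Tf2NH (18 mol %), CH2Cl2, −78 → −40 °C
Reagents that add atoms: none
Why: The protonated oxazaborolidine binds the dienone carbonyl and activates one of the two enantiotopic enone double bonds for a concerted but asynchronous endo [4+2] cycloaddition, in which the oxygen-bearing diene terminus (C8) attacks the β-carbon C8a and the CH2 terminus (C5) closes onto C4a; the closest known reactions are oxazaborolidinium-catalysed Diels–Alder reactions of 2-silyloxy dienes with quinone monoketals and cyclic enones. Ring B (C4a, C5, C6, C7, C8, C8a) is closed in this [4+2] mode, suprafacial on both partners. C4a and C8a should come out cis because both bonds form on one face of the ring cis-alkene, their sense relative to C1 should follow from approach of the diene anti to the larger CH2OPMB arm (which also makes C1 stereogenic), and the absolute sense from the catalyst's choice of enone. C8 is set by the endo transition state and is only provisional (corrected in step 9). The step needs regioselectivity, secured by the 7-silyloxy group, group selectivity between the two enones, secured by the chiral Lewis acid, and facial selectivity, secured by the size difference between CH2OPMB and CH3.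

Step 7
Reactants: 9 cis-fused adduct
Product: 10 C4 allylic alcohol (4-OH trans to 4a-H and cis to C5)
Conditions: i-Bu2AlH, CH2Cl2, −78 °C
Reagents that add atoms: none
Why: 1,2-Reduction of the enone, in which hydride should add to the face away from ring B (anti to the C4a–C5 bond) so that the hydroxyl ends up on the ring B face, while the aprotic conditions keep the silyl enol ether.

Step 8
Reactants: 10 C4 allylic alcohol
Product: 12 C2 N,N-dimethylacetamide (C3=C4 alkene; 2-H cis to 4a-H), via ketene N,O-acetal 11 (not isolated)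
Conditions: MeC(OMe)2NMe2, xylene, 140 °C
Reagents that add atoms: N,N-dimethylacetamide dimethyl acetal COC(C)(OC)N(C)C
Why: Eschenmoser–Claisen rearrangement, whose suprafacial [3,3] shift transfers the C4–O configuration to C2 (new C2–C1′ bond on the face of ring B and of the C1 methyl) and moves the double bond to C3=C4.

Step 9
Reactants: 12 C2 N,N-dimethylacetamide
Product: 14 C7 ketone with the target configuration at C6 and C8, via unequilibrated ketone 13 (not isolated)
Conditions: Bu4NF, AcOH, THF, 0 °C; then NaOMe (cat.), MeOH, rt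
Reagents that add atoms: none
Why: Desilylation frees the C7 ketone and base-mediated enolisation should equilibrate C6 and C8 to the thermodynamic epimers, the 8-methyl axial and anti to the quaternary C1 (its epimer has a syn-pentane contact with a C1 substituent) and the 6-methyl equatorial (its epimer would be 1,3-diaxial to the 8-methyl).

Step 10
Reactants: 14 C7 ketone
Product: 15 C7 tosylhydrazone
Conditions: TsNHNH2, PPTS (cat.), EtOH, 70 °C
Reagents that add atoms: 4-methylbenzenesulfonohydrazide Cc1ccc(cc1)S(=O)(=O)NN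
Why: Acid-catalysed condensation of the ketone with the sulfonyl hydrazide should give the tosylhydrazone without disturbing the thermodynamically set α-centres.

Step 11
Reactants: 15 C7 tosylhydrazone
Product: 16 (1S,2R,4aS,6R,8R,8aS)-decalin amide with C7 as CH2
Conditions: catecholborane, CHCl3, 0 °C; then NaOAc·3H2O, reflux
Reagents that add atoms: none
Why: Caglioti-type tosylhydrazone reduction, in which hydride adds to C=N, sulfinate is lost and the diazene expels N2, should turn the temporary C7 carbonyl into CH2 without touching the amide, the alkene or the α-stereocentres.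

Step 12
Reactants: 17 propanal
Product: 18 (3S,4S)-4-methylhex-5-en-3-ol
Conditions: cis-2-butene, n-BuLi, KOt-Bu, THF, −78 → −45 °C; (+)-Ipc2BOMe, −78 °C; BF3·OEt2; 17, −78 °C; NaOH, H2O2
Reagents that add atoms: cis-2-butene C/C=C\C
Why: Brown crotylboration, in which the (Z)-crotylborane reacts through a chair transition state to give the syn adduct and the Ipc antipode derived from (−)-α-pinene is the one expected to give the (3S,4S) enantiomer.

Step 13
Reactants: 18 (3S,4S)-4-methylhex-5-en-3-ol
Product: 19 tert-butyldimethylsilyl ether of 18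
Conditions: TBSCl, imidazole, DMF, rt
Reagents that add atoms: tert-butyldimethylsilyl chloride CC(C)(C)[Si](C)(C)Cl
Why: Silylation protects the secondary alcohol for the organolithium and oxidation steps that follow.

Step 14
Reactants: 19 tert-butyldimethylsilyl ether of 18
Product: 20 (2E,4S,5S)-5-(tert-butyldimethylsilyloxy)-4-methylhept-2-enal
Conditions: crotonaldehyde (5 equiv), second-generation Hoveyda–Grubbs catalyst (5 mol %), CH2Cl2, 40 °C
Reagents that add atoms: (E)-but-2-enal C/C=C/C=O
Why: Olefin cross-metathesis of the terminal alkene with the enal partner should give the (E)-enal under thermodynamic control with loss of propene.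

Step 15
Reactants: 20 (2E,4S,5S)-5-(tert-butyldimethylsilyloxy)-4-methylhept-2-enal
Product: 21 (1E,3E,5S,6S)-6-(tert-butyldimethylsilyloxy)-1-iodo-5-methylocta-1,3-diene
Conditions: CrCl2, CHI3, THF/dioxane, 0 °C → rt
Reagents that add atoms: iodoform IC(I)I
Why: Takai olefination should convert the aldehyde into the (E)-vinyl iodide and so complete the (E,E)-iododiene.

Step 16
Reactants: 21 (1E,3E,5S,6S)-6-(tert-butyldimethylsilyloxy)-1-iodo-5-methylocta-1,3-diene, 16 decalin amide
Product: 23 C2′ dienyl ketone, via dienyllithium 22 (not isolated)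
Conditions: t-BuLi (2.1 equiv), Et2O, −78 °C; then 16, −78 → 0 °C; NH4Cl aq.
Reagents that add atoms: none
Why: Iodine–lithium exchange proceeds with retention of the diene geometry and the dienyllithium should add once to the tertiary amide (stable tetrahedral intermediate) to give the ketone on work-up.

Step 17
Reactants: 23 C2′ dienyl ketone
Product: 24 (2′R)-dienyl alcohol
Conditions: (S)-Me-CBS (1 equiv), catecholborane, toluene, −78 °C
Reagents that add atoms: none
Why: Corey–Bakshi–Shibata reduction, in which the dienyl group acts as the large substituent so that the (S)-oxazaborolidine should deliver hydride 1,2 to give the (R)-carbinol.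

Step 18
Reactants: 24 (2′R)-dienyl alcohol
Product: 25 2′,8′-bis(tert-butyldimethylsilyl) ether
Conditions: TBSOTf, 2,6-lutidine, CH2Cl2, −78 °C
Reagents that add atoms: tert-butyldimethylsilyl trifluoromethanesulfonate CC(C)(C)[Si](C)(C)OS(=O)(=O)C(F)(F)F
Why: Silylation under buffered conditions protects the ionisable dienyl carbinol before the oxidations at the C1 arm.

Step 19
Reactants: 25 2′,8′-bis(tert-butyldimethylsilyl) ether
Product: 26 primary alcohol at the C1 arm
Conditions: DDQ, CH2Cl2/pH 7 buffer, 0 °C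
Reagents that add atoms: none
Why: Oxidative cleavage of the 4-methoxybenzyl ether should free the neopentyl alcohol while both silyl ethers stay in place.

Step 20
Reactants: 26 primary alcohol at the C1 arm
Product: 27 C1 carbaldehyde
Conditions: Dess–Martin periodinane, NaHCO3, CH2Cl2, rt
Reagents that add atoms: none
Why: Dess–Martin oxidation gives the non-enolisable aldehyde that becomes the acyl carbon.

Step 21
Reactants: 28 4-methoxy-1,5-dihydro-2H-pyrrol-2-one
Product: 29 3-bromo-4-methoxy-1,5-dihydro-2H-pyrrol-2-one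
Conditions: NBS, CH2Cl2, 0 °C
Reagents that add atoms: N-bromosuccinimide BrN1C(=O)CCC1=O
Why: Electrophilic bromination should occur at C3, the nucleophilic carbon of the vinylogous carbamate, and fixes the site of later metalation.

Step 22
Reactants: 29 3-bromo-4-methoxy-1,5-dihydro-2H-pyrrol-2-one, 27 C1 carbaldehyde
Product: 31 C1 carbinol bearing the O-methyl tetramate (mixture of carbinol epimers), via N-potassio C-lithio dianion 30 (not isolated)
Conditions: KH, THF, 0 °C; t-BuLi (2 equiv), −78 °C; then 27, −78 °C; NH4Cl aq.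
Reagents that add atoms: none
Why: N-Deprotonation shields the lactam carbonyl, bromine–lithium exchange gives the C3-lithio species regiospecifically, and its 1,2-addition to the aldehyde joins the purchased, intact heterocycle without any ring closure, the new carbinol centre being erased in step 23.

Step 23
Reactants: 31 C1 carbinol
Product: 32 3-acyl-4-methoxypyrrolinone
Conditions: Dess–Martin periodinane, NaHCO3, CH2Cl2, rt
Reagents that add atoms: none
Why: Dess–Martin oxidation of the secondary carbinol gives the acyl group on the tetramate.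

Step 24
Reactants: 32 3-acyl-4-methoxypyrrolinone
Product: 33 bis(silyl) ether of the target tetramic acid
Conditions: NaOH (1 M aq.), THF/MeOH, rt; then pH 3
Reagents that add atoms: sodium hydroxide [Na+].[OH-]
Why: Hydroxide addition–elimination at C4 of the doubly activated methyl enol ether should release the 3-acyltetramic acid while the silyl ethers survive.

Step 25
Reactants: 33 bis(silyl) ether of the target tetramic acid
Product: 34 CNP0117518.2
Conditions: HF·pyridine, pyridine, THF, 0 °C → rt
Reagents that add atoms: none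
Why: Buffered fluoride desilylation should remove both silyl ethers without ionising the dienyl carbinol.

**Compound list**

1 | benzoic acid | OC(=O)c1ccccc1 | starting material
2 | dilithium (cyclohexa-2,5-dien-1-ylidene)methanediolate (Birch enediolate) | [Li+].[Li+].[O-]C([O-])=C1C=CCC=C1 | intermediate
3 | 1-methylcyclohexa-2,5-diene-1-carboxylic acid | CC1(C(=O)O)C=CCC=C1 | intermediate
4 | (1-methylcyclohexa-2,5-dien-1-yl)methanol | CC1(CO)C=CCC=C1 | intermediate
5 | 1-methoxy-4-{[(1-methylcyclohexa-2,5-dien-1-yl)methoxy]methyl}benzene | COc1ccc(COCC2(C)C=CCC=C2)cc1 | intermediate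
6 | 4-{[(4-methoxybenzyl)oxy]methyl}-4-methylcyclohexa-2,5-dien-1-one | COc1ccc(COCC2(C)C=CC(=O)C=C2)cc1 | intermediate
7 | 2-methylpent-1-en-3-one | CCC(=O)C(C)=C | starting material
8 | (3Z)-2-methyl-3-[(triisopropylsilyl)oxy]penta-1,3-diene | C/C=C(\O[Si](C(C)C)(C(C)C)C(C)C)C(C)=C | intermediate
9 | cis-fused adduct (target numbering): 1-{[(4-methoxybenzyl)oxy]methyl}-1,6,8-trimethyl-7-[(triisopropylsilyl)oxy]-4a,5,8,8a-tetrahydronaphthalen-4(1H)-one; 4a-H, 8a-H and 8-H on the face of CH2OPMB, 1-CH3 on the other face | COc1ccc(COC[C@@]2(C)C=CC(=O)[C@@H]3CC(C)=C(O[Si](C(C)C)(C(C)C)C(C)C)[C@H](C)[C@H]23)cc1 | intermediate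
10 | C4 allylic alcohol of 9; 4-OH trans to 4a-H (on the ring B face) | COc1ccc(COC[C@@]2(C)C=C[C@H](O)[C@@H]3CC(C)=C(O[Si](C(C)C)(C(C)C)C(C)C)[C@H](C)[C@H]23)cc1 | intermediate
11 | O-[1-(dimethylamino)vinyl] ketene N,O-acetal of 10 | COc1ccc(COC[C@@]2(C)C=C[C@H](OC(=C)N(C)C)[C@@H]3CC(C)=C(O[Si](C(C)C)(C(C)C)C(C)C)[C@H](C)[C@H]23)cc1 | intermediate
12 | 2-(hexahydronaphthalen-2-yl)-N,N-dimethylacetamide with C3=C4 alkene and 7-silyl enol ether; 2-H cis to 4a-H and 8a-H; 8-CH3 still cis to C1 | CN(C)C(=O)C[C@@H]1C=C[C@@H]2CC(C)=C(O[Si](C(C)C)(C(C)C)C(C)C)[C@H](C)[C@@H]2[C@@]1(C)COCc1ccc(OC)cc1 | intermediate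
13 | C7 ketone as released (8-CH3 cis to C1, C6 not yet equilibrated) | CN(C)C(=O)C[C@@H]1C=C[C@@H]2CC(C)C(=O)[C@H](C)[C@@H]2[C@@]1(C)COCc1ccc(OC)cc1 | intermediate
14 | C7 ketone with target configuration at C6 and C8 (8-CH3 anti to C1, 6-CH3 equatorial) | CN(C)C(=O)C[C@@H]1C=C[C@@H]2C[C@H](C)C(=O)[C@@H](C)[C@@H]2[C@@]1(C)COCc1ccc(OC)cc1 | intermediate
15 | C7 tosylhydrazone of 14 | CN(C)C(=O)C[C@@H]1C=C[C@@H]2C[C@H](C)C(=NNS(=O)(=O)c3ccc(C)cc3)[C@@H](C)[C@@H]2[C@@]1(C)COCc1ccc(OC)cc1 | intermediate
16 | 2-[(1S,2R,4aS,6R,8R,8aS)-1-{[(4-methoxybenzyl)oxy]methyl}-1,6,8-trimethyl-1,2,4a,5,6,7,8,8a-octahydronaphthalen-2-yl]-N,N-dimethylacetamide | CN(C)C(=O)C[C@@H]1C=C[C@@H]2C[C@H](C)C[C@@H](C)[C@@H]2[C@@]1(C)COCc1ccc(OC)cc1 | intermediate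
17 | propanal | CCC=O | starting material
18 | (3S,4S)-4-methylhex-5-en-3-ol | CC[C@H](O)[C@@H](C)C=C | intermediate
19 | tert-butyldimethyl{[(3S,4S)-4-methylhex-5-en-3-yl]oxy}silane | CC[C@H](O[Si](C)(C)C(C)(C)C)[C@@H](C)C=C | intermediate
20 | (2E,4S,5S)-5-[(tert-butyldimethylsilyl)oxy]-4-methylhept-2-enal | CC[C@H](O[Si](C)(C)C(C)(C)C)[C@@H](C)/C=C/C=O | intermediate
21 | (1E,3E,5S,6S)-6-[(tert-butyldimethylsilyl)oxy]-1-iodo-5-methylocta-1,3-diene | CC[C@H](O[Si](C)(C)C(C)(C)C)[C@@H](C)/C=C/C=C/I | intermediate
22 | (1E,3E,5S,6S)-6-[(tert-butyldimethylsilyl)oxy]-5-methylocta-1,3-dien-1-yllithium | CC[C@H](O[Si](C)(C)C(C)(C)C)[C@@H](C)/C=C/C=C/[Li] | intermediate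
23 | C2′ ketone: (3E,5E,7S,8S)-8-silyloxy-7-methyldeca-3,5-dien-2-one attached through C1′ to C2 of the decalin of 16 | CC[C@H](O[Si](C)(C)C(C)(C)C)[C@@H](C)/C=C/C=C/C(=O)C[C@@H]1C=C[C@@H]2C[C@H](C)C[C@@H](C)[C@@H]2[C@@]1(C)COCc1ccc(OC)cc1 | intermediate
24 | (2′R)-alcohol of 23 | CC[C@H](O[Si](C)(C)C(C)(C)C)[C@@H](C)/C=C/C=C/[C@H](O)C[C@@H]1C=C[C@@H]2C[C@H](C)C[C@@H](C)[C@@H]2[C@@]1(C)COCc1ccc(OC)cc1 | intermediate
25 | 2′,8′-bis(tert-butyldimethylsilyl) ether with the 4-methoxybenzyl ether at the C1 arm | CC[C@H](O[Si](C)(C)C(C)(C)C)[C@@H](C)/C=C/C=C/[C@H](O[Si](C)(C)C(C)(C)C)C[C@@H]1C=C[C@@H]2C[C@H](C)C[C@@H](C)[C@@H]2[C@@]1(C)COCc1ccc(OC)cc1 | intermediate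
26 | primary alcohol: [(1S,2R,4aS,6R,8R,8aS)-2-(bis-silylated side chain)-1,6,8-trimethyl-octahydronaphthalen-1-yl]methanol | CC[C@H](O[Si](C)(C)C(C)(C)C)[C@@H](C)/C=C/C=C/[C@H](O[Si](C)(C)C(C)(C)C)C[C@@H]1C=C[C@@H]2C[C@H](C)C[C@@H](C)[C@@H]2[C@@]1(C)CO | intermediate
27 | corresponding octahydronaphthalene-1-carbaldehyde | CC[C@H](O[Si](C)(C)C(C)(C)C)[C@@H](C)/C=C/C=C/[C@H](O[Si](C)(C)C(C)(C)C)C[C@@H]1C=C[C@@H]2C[C@H](C)C[C@@H](C)[C@@H]2[C@@]1(C)C=O | intermediate
28 | 4-methoxy-1,5-dihydro-2H-pyrrol-2-one | COC1=CC(=O)NC1 | starting material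
29 | 3-bromo-4-methoxy-1,5-dihydro-2H-pyrrol-2-one | COC1=C(Br)C(=O)NC1 | intermediate
30 | 3-lithio-4-methoxy-1-potassio-1,5-dihydro-2H-pyrrol-2-one | COC1=C([Li])C(=O)N([K])C1 | intermediate
31 | carbinol: 3-[hydroxy(decalin-1-yl)methyl]-4-methoxy-1,5-dihydro-2H-pyrrol-2-one, carbinol carbon as an epimer mixture | CC[C@H](O[Si](C)(C)C(C)(C)C)[C@@H](C)/C=C/C=C/[C@H](O[Si](C)(C)C(C)(C)C)C[C@@H]1C=C[C@@H]2C[C@H](C)C[C@@H](C)[C@@H]2[C@@]1(C)C(O)C1=C(OC)CNC1=O | intermediate
32 | 3-(decalin-1-ylcarbonyl)-4-methoxy-1,5-dihydro-2H-pyrrol-2-one, bis-silylated | CC[C@H](O[Si](C)(C)C(C)(C)C)[C@@H](C)/C=C/C=C/[C@H](O[Si](C)(C)C(C)(C)C)C[C@@H]1C=C[C@@H]2C[C@H](C)C[C@@H](C)[C@@H]2[C@@]1(C)C(=O)C1=C(OC)CNC1=O | intermediate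
33 | 2′,8′-bis(tert-butyldimethylsilyl) ether of the target | CC[C@H](O[Si](C)(C)C(C)(C)C)[C@@H](C)/C=C/C=C/[C@H](O[Si](C)(C)C(C)(C)C)C[C@@H]1C=C[C@@H]2C[C@H](C)C[C@@H](C)[C@@H]2[C@@]1(C)C(=O)C1=C(O)CNC1=O | intermediate
34 | CNP0117518.2: 3-{[(1S,2R,4aS,6R,8R,8aS)-2-[(2R,3E,5E,7S,8S)-2,8-dihydroxy-7-methyldeca-3,5-dien-1-yl]-1,6,8-trimethyl-1,2,4a,5,6,7,8,8a-octahydronaphthalen-1-yl]carbonyl}-4-hydroxy-1,5-dihydro-2H-pyrrol-2-one | CC[C@H](O)[C@@H](C)/C=C/C=C/[C@H](O)C[C@@H]1C=C[C@@H]2C[C@H](C)C[C@@H](C)[C@@H]2[C@@]1(C)C(=O)C1=C(O)CNC1=O | target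

**Totals.** Total step count: 25. Longest linear sequence: 19 steps (steps 1–4, 6–11, 16–20, 22–25).

**Steps most likely to fail**

1. Step 6. The catalyst may discriminate the two enantiotopic enone double bonds poorly, the diene may not approach cleanly anti to the CH2OPMB arm, and bond formation beside the quaternary carbon may be slow. A minor syn-diastereomer would be removed by chromatography. Fallback, setting out from 6 and 8: the cycloaddition is run without chiral information (Me2AlCl, CH2Cl2, −40 °C), which should give 9 together with its mirror image, the enantiomeric adduct F1. Reduction as in step 7 then gives 10 together with the enantiomeric allylic alcohol F2. Kinetic resolution with Burkholderia cepacia lipase and vinyl acetate (t-BuOMe, 30 °C) is assumed to acetylate F2 to the allylic acetate F3, which is separated. Unreacted 10 rejoins the route at 10.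

2. Step 8. The sigmatropic shift has to form a C–C bond beside the quaternary C1 on the more crowded face, and thermal elimination of the allylic C4 oxygen to a diene may outrun it. Fallback, setting out from 10: acetylation (Ac2O, DMAP, pyridine) gives the allylic acetate F4. Ireland–Claisen rearrangement through the silyl ketene acetal (LiN(i-Pr)2, TBSCl, THF/HMPA, −78 → 60 °C; aqueous work-up) should give the carboxylic acid F5 at far lower temperature. Amide coupling with Me2NH·HCl (EDC, HOBt, i-Pr2NEt, CH2Cl2) comes back to the route at 12.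

3. Step 10. Condensation at the doubly α-branched ketone may be slow or incomplete. Fallback, setting out from 14: NaBH4 (MeOH, 0 °C → rt) gives the C7 alcohol F6 (either epimer serves). NaH, CS2, then MeI give the S-methyl xanthate F7. Barton–McCombie deoxygenation (Bu3SnH, AIBN, toluene, 110 °C) should give 16, where the route is rejoined (steps 10 and 11 are bypassed).

**Further compounds**

F1 | step 6 | enantiomer of adduct 9 | COc1ccc(COC[C@]2(C)C=CC(=O)[C@H]3CC(C)=C(O[Si](C(C)C)(C(C)C)C(C)C)[C@@H](C)[C@@H]23)cc1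
F2 | step 6 | enantiomer of allylic alcohol 10 | COc1ccc(COC[C@]2(C)C=C[C@@H](O)[C@H]3CC(C)=C(O[Si](C(C)C)(C(C)C)C(C)C)[C@@H](C)[C@@H]23)cc1
F3 | step 6 | acetate of the enantiomeric allylic alcohol | COc1ccc(COC[C@]2(C)C=C[C@@H](OC(C)=O)[C@H]3CC(C)=C(O[Si](C(C)C)(C(C)C)C(C)C)[C@@H](C)[C@@H]23)cc1
F4 | step 8 | C4 acetate of 10 | COc1ccc(COC[C@@]2(C)C=C[C@H](OC(C)=O)[C@@H]3CC(C)=C(O[Si](C(C)C)(C(C)C)C(C)C)[C@H](C)[C@H]23)cc1
F5 | step 8 | C2 acetic acid corresponding to amide 12 | OC(=O)C[C@@H]1C=C[C@@H]2CC(C)=C(O[Si](C(C)C)(C(C)C)C(C)C)[C@H](C)[C@@H]2[C@@]1(C)COCc1ccc(OC)cc1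
F6 | step 10 | C7 alcohol from ketone 14 (C7 epimer mixture) | CN(C)C(=O)C[C@@H]1C=C[C@@H]2C[C@H](C)C(O)[C@@H](C)[C@@H]2[C@@]1(C)COCc1ccc(OC)cc1
F7 | step 10 | O-(C7) S-methyl xanthate of F6 | CN(C)C(=O)C[C@@H]1C=C[C@@H]2C[C@H](C)C(OC(=S)SC)[C@@H](C)[C@@H]2[C@@]1(C)COCc1ccc(OC)cc1
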